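**Retrosynthetic overview**
1. Locants (cembrane type): C1 = ring-fusion CH carrying C15 (C16 = exo-methylene, C17 = C=O); C2 = its ring CH2; C3=C4 and C7=C8 = the E-alkenes; C11–Cl; C12–OH; C14 = O–CH.
2. Last operations: α-methylenation (C16) of the saturated trans-fused γ-lactone, which comes from oxidation of a 2-ethoxyoxolane.
3. Key disconnection: C2–C3 (closes the 14-membered carbocycle) together with C1–C15 (closes the oxolane just before it, same flask), by a nickel-mediated radical cascade of an acyclic bromoacetal of a C14 vinyl carbinol that ends in an (E)-alkenyl iodide at C3. Ring order: oxolane, then carbocycle.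
4. Enabling feature: C2 is the methylene exocyclic to the five-membered lactone ring at its β-carbon C1 and is also bonded to the vinylic CH (C3) of the E-trisubstituted C3=C4 alkene. C2 is therefore the radical terminus of a 5-exo closure of C15 onto C1=C2 (tether C14–O–C17–C15), and C3 can enter as a geometry-defined alkenyl halide.
5. Acyclic precursor: C14 by Noyori transfer hydrogenation of an ynone; C12 by Cornforth-controlled aldol addition to an (S)-α-chloro methyl ketone; C11 by Sharpless epoxidation/chloride opening; chain from (E)-geranylacetone by Negishi carboalumination–iodination.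

Key step: step 12

Remark on the chemistry: isomerically pure (E)-geranylacetone is taken as commercial; the acetal carbon of 17 to 19 and the α-carbon of 23 and 24 arise as epimer mixtures whose stereogenicity is erased in steps 13 and 16.

**Step 1**
Reactants: 1 (E)-geranylacetone
Product: 4 (5E)-6,10-dimethylundeca-5,9-dien-1-yne, via lithium enolate 2 (not isolated), via enol phosphate 3 (not isolated)
Conditions: LiN(iPr)2 (1.05 equiv), THF, −78 °C; ClP(O)(OEt)2, −78 °C → rt; LiN(iPr)2 (2.3 equiv), −78 °C → rt; H2O
Reagents that add atoms: none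
Why: Kinetic deprotonation at the methyl group, O-phosphorylation and amide-induced elimination of diethyl phosphate (Negishi conversion of a methyl ketone into a terminal alkyne) should give the enyne without touching the two trisubstituted alkenes.

**Step 2**
Reactants: 4 (5E)-6,10-dimethylundeca-5,9-dien-1-yne
Product: 6 (1E,5E)-1-iodo-2,6,10-trimethylundeca-1,5,9-triene, via alkenylalane 5 (not isolated)
Conditions: Me3Al (2.5 equiv), Cp2ZrCl2 (0.25 equiv), CH2Cl2, 0 °C → rt; then I2, THF, −30 → 0 °C
Reagents that add atoms: trimethylaluminium, C[Al](C)C; iodine, II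
Why: Zirconium-catalysed syn-carboalumination of the terminal alkyne (Negishi carboalumination) puts the new methyl on the internal carbon and aluminium on the terminal one, and iodinolysis with retention fixes the E geometry of the trisubstituted alkenyl iodide.

**Step 3**
Reactants: 6 (1E,5E)-1-iodo-2,6,10-trimethylundeca-1,5,9-triene
Product: 7 (2E,6E,10E)-11-iodo-2,6,10-trimethylundeca-2,6,10-trien-1-ol
Conditions: SeO2 (0.3 equiv), t-BuOOH (70% aq., 3 equiv), salicylic acid (0.1 equiv), CH2Cl2, 0 °C → rt
Reagents that add atoms: selenium dioxide, O=[Se]=O (oxygen donor, re-formed by tert-butyl hydroperoxide, CC(C)(C)OO)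
Why: Catalytic SeO2/t-BuOOH allylic oxidation (ene reaction followed by [2,3]-sigmatropic shift) should select the E-methyl group of the terminal isopropylidene unit, the iodo-alkene being deactivated and the internal alkene slower.

**Step 4**
Reactants: 7 (2E,6E,10E)-11-iodo-2,6,10-trimethylundeca-2,6,10-trien-1-ol
Product: 8 (2R,3R)-2,3-epoxy alcohol
Conditions: Ti(OiPr)4 (0.1 equiv), D-(−)-diethyl tartrate (0.12 equiv), t-BuOOH (2 equiv, anhydrous), 4 Å MS, CH2Cl2, −20 °C
Reagents that add atoms: tert-butyl hydroperoxide, CC(C)(C)OO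
Why: Sharpless asymmetric epoxidation acts only on the allylic alcohol alkene, and with D-(−)-diethyl tartrate the oxygen is delivered to the face that gives the (2R,3R)-epoxy alcohol (the mirror image of the (2S,3S) series formed from E-allylic alcohols with the L-(+)-tartrate).

**Step 5**
Reactants: 8 (2R,3R)-2,3-epoxy alcohol
Product: 9 (2R,3S)-3-chloro-1,2-diol
Conditions: ClTi(OiPr)3 (1.5 equiv), CH2Cl2, 0 °C → rt; aqueous work-up
Reagents that add atoms: chlorotitanium triisopropoxide, CC(C)O[Ti](Cl)(OC(C)C)OC(C)C
Why: Titanium-assisted ring opening of the 2,3-epoxy alcohol, in which chloride is delivered from the alkoxide-bound metal to C3 with inversion because the quaternary C2 cannot undergo SN2 attack, sets the (S)-configured secondary chloride.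

**Step 6**
Reactants: 9 (2R,3S)-3-chloro-1,2-diol
Product: 10 (3S,6E,10E)-3-chloro-11-iodo-6,10-dimethylundeca-6,10-dien-2-one
Conditions: NaIO4 (1.5 equiv), THF/H2O (2:1), 0 °C → rt
Reagents that add atoms: none
Why: Periodate glycol cleavage (Malaprade reaction) of the primary/tertiary 1,2-diol gives the methyl ketone under neutral conditions that should not epimerise the α-chloro stereocenter, which alone is carried on.

**Step 7**
Reactants: 10 (3S)-α-chloro methyl ketone; 11 4-(trimethylsilyl)but-3-yn-2-one
Product: 13 (5R,6S)-β-hydroxy ynone, via lithium enolate 12 (not isolated)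
Conditions: 11, LiN(SiMe3)2 (1.1 equiv), THF, −78 °C; then 10, −78 °C, 1 h; AcOH, −78 °C
Reagents that add atoms: none
Why: Aldol addition of the lithium enolate of the alkynyl methyl ketone to the activated α-chloro ketone should follow the Cornforth model (C–Cl anti to C=O, attack past the α-hydrogen) and so give the anti chlorohydrin with the (5R)-tertiary carbinol, the cold acidic quench forestalling retro-aldol and epoxide closure.

**Step 8**
Reactants: 13 (5R,6S)-β-hydroxy ynone
Product: 14 (3S,5R,6S)-silylalkynyl diol
Conditions: Ru[(S,S)-TsDPEN](p-cymene) (preformed amido complex, 2 mol%), i-PrOH, rt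
Reagents that add atoms: none
Why: Noyori asymmetric transfer hydrogenation of the alkynyl ketone is reagent-controlled, the alkynyl group taking the place of the aryl group in the usual model, so that the (S,S)-catalyst should give the (3S)-propargylic alcohol whatever the neighbouring stereocenters.

**Step 9**
Reactants: 14 (3S,5R,6S)-silylalkynyl diol
Product: 15 (3S,5R,6S)-terminal alkynyl diol
Conditions: Bu4NF (1.2 equiv), AcOH (1.2 equiv), THF, 0 °C
Reagents that add atoms: none
Why: Fluoride-induced protodesilylation of the alkynylsilane, buffered with acetic acid so that no alkoxide strong enough to close the chlorohydrin to an epoxide is formed.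

**Step 10**
Reactants: 15 (3S,5R,6S)-terminal alkynyl diol
Product: 16 (3S,5R,6S)-vinyl carbinol diol
Conditions: H2 (1 atm), Pd/CaCO3 poisoned with Pb(OAc)2 (Lindlar catalyst), quinoline, EtOAc, rt, stopped after 1 equiv H2
Reagents that add atoms: none
Why: Lindlar semi-hydrogenation of the terminal alkyne stops at the vinyl group, and the poisoned catalyst with quinoline should leave the trisubstituted alkenes, the secondary chloride and the hindered alkenyl iodide untouched if the uptake of hydrogen is monitored.

**Step 11**
Reactants: 16 (3S,5R,6S)-vinyl carbinol diol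
Product: 17 bromoacetal of the secondary allylic alcohol
Conditions: NBS (1.2 equiv), ethyl vinyl ether (5 equiv), 2,6-lutidine (0.2 equiv), CH2Cl2, −40 → −20 °C
Reagents that add atoms: N-bromosuccinimide, O=C1CCC(=O)N1Br; ethyl vinyl ether, C=COCC
Why: Bromoacetalisation (first stage of a Ueno–Stork sequence) in which NBS brominates the electron-rich enol ether far faster than the trisubstituted alkenes and the oxocarbenium ion is trapped by the secondary allylic hydroxyl while the hindered tertiary one stays free, the new acetal carbon being an epimer mixture that disappears in step 13.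

**Step 12**
Reactants: 17 bromoacetal of the secondary allylic alcohol
Product: 18 macrocyclic trans-fused 2-ethoxyoxolane
Conditions: NiBr2·DME (0.3 equiv), 4,4′-di-tert-butyl-2,2′-bipyridine (0.36 equiv), Mn powder (4 equiv), DMA, 30 °C, 17 added over 16 h by syringe pump (final 2 mM)
Reagents that add atoms: none
Why: Proposed new method: zerovalent nickel (made from NiBr2 and Mn) inserts into the alkenyl C–I bond with retention, a univalent nickel species takes the bromine atom from the bromoacetal, the C15 radical adds to C1=C2 and the new primary C2 radical is caught by the alkenylnickel centre, where reductive elimination from trivalent nickel forms the C2–C3 bond; the closest known reaction type is the nickel-catalysed reductive radical cyclisation/cross-coupling of alkene-tethered haloacetals with external aryl or alkenyl halides (a Ueno–Stork cyclisation that ends in a cross-electrophile coupling), used here with the alkenyl halide placed in the same molecule. The oxolane ring closes in the 5-exo-trig mode and the 14-membered carbocycle closes in the C(sp3)–C(sp2) reductive elimination at nickel. The new stereocenter C1 is controlled by C14, because in the chair-like Beckwith–Houk transition state the C13 chain is pseudo-equatorial and C2 therefore ends trans to it on the oxolane, the usual 4,5-trans outcome of Ueno–Stork closures of 1-substituted allyl acetals. The step needs cyclisation before coupling, which the fast 5-exo closure of the β-alkoxyalkyl radical secures at millimolar concentration, ring closure instead of oligomerisation, which slow addition of 17 to an excess of catalyst secures, and an unchanged E alkene, which the stereoretentive insertion and reductive elimination at the alkenyl carbon secure. The unactivated secondary chloride, the free tertiary alcohol and the trisubstituted alkenes should be inert to the NiBr2/bipyridine/Mn system at 30 °C.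

**Step 13**
Reactants: 18 macrocyclic trans-fused 2-ethoxyoxolane
Product: 20 trans-fused γ-lactone, via lactol 19 (not isolated)
Conditions: CrO3, H2SO4, H2O/acetone (Jones reagent), 0 °C, 30 min
Reagents that add atoms: water, O
Why: Jones oxidation of a 2-alkoxyoxolane, in which the acid hydrolyses the acetal to the lactol and chromic acid oxidises it at once to the γ-lactone, while the tertiary alcohol cannot be oxidised and is kept from ionising by the adjacent C–Cl bond.

**Step 14**
Reactants: 20 trans-fused γ-lactone
Product: 21 lactone trimethylsilyl ether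
Conditions: 1-(trimethylsilyl)imidazole (3 equiv), CH2Cl2, rt
Reagents that add atoms: 1-(trimethylsilyl)imidazole, C[Si](C)(C)n1ccnc1
Why: Silylation of the hindered tertiary alcohol with the strong neutral donor trimethylsilylimidazole masks the chlorohydrin so that the base of step 15 cannot close it to an epoxide.

**Step 15**
Reactants: 21 lactone trimethylsilyl ether
Product: 23 α-(dimethylaminomethyl) lactone, via lactone lithium enolate 22 (not isolated)
Conditions: LiN(iPr)2 (1.2 equiv), THF, −78 °C; then CH2=NMe2+ I− (Eschenmoser's salt, 3 equiv), −78 °C → rt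
Reagents that add atoms: N,N-dimethylmethyleneiminium iodide, C=[N+](C)C.[I-]
Why: Mannich reaction of the lactone lithium enolate with Eschenmoser's salt, where the configuration of the new α-carbon does not matter because it becomes trigonal in step 16.

**Step 16**
Reactants: 23 α-(dimethylaminomethyl) lactone
Product: 25 α-methylene lactone trimethylsilyl ether, via ammonium iodide 24 (not isolated)
Conditions: MeI (10 equiv), MeOH, rt; then NaHCO3 (aq), EtOAc, rt
Reagents that add atoms: none
Why: Exhaustive methylation to the quaternary ammonium salt followed by bicarbonate-induced E1cB elimination of trimethylamine (Hofmann-type elimination of a Mannich base) gives the α-methylene lactone without strong base.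

**Step 17**
Reactants: 25 α-methylene lactone trimethylsilyl ether
Product: 26 target CNP0247658.1
Conditions: HCl (1 M aq), THF, 0 °C
Reagents that add atoms: none
Why: Mild acid hydrolysis of the tertiary trimethylsilyl ether frees the hydroxyl and should leave the α-methylene lactone, the chloride and the alkenes untouched.

**Compound list**
1 | (5E)-6,10-dimethylundeca-5,9-dien-2-one [(E)-geranylacetone] | CC(=O)CC/C=C(\C)CCC=C(C)C | starting material
2 | lithium (5E)-6,10-dimethylundeca-1,5,9-trien-2-olate | [Li]OC(=C)CC/C=C(\C)CCC=C(C)C | intermediate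
3 | diethyl (5E)-6,10-dimethylundeca-1,5,9-trien-2-yl phosphate | C=C(OP(=O)(OCC)OCC)CC/C=C(\C)CCC=C(C)C | intermediate
4 | (5E)-6,10-dimethylundeca-5,9-dien-1-yne | C#CCC/C=C(\C)CCC=C(C)C | intermediate
5 | dimethyl[(1E,5E)-2,6,10-trimethylundeca-1,5,9-trien-1-yl]aluminium | C[Al](C)/C=C(\C)CC/C=C(\C)CCC=C(C)C | intermediate
6 | (1E,5E)-1-iodo-2,6,10-trimethylundeca-1,5,9-triene | I/C=C(\C)CC/C=C(\C)CCC=C(C)C | intermediate
7 | (2E,6E,10E)-11-iodo-2,6,10-trimethylundeca-2,6,10-trien-1-ol | I/C=C(\C)CC/C=C(\C)CC/C=C(\C)CO | intermediate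
8 | [(2R,3R)-3-[(3E,7E)-8-iodo-3,7-dimethylocta-3,7-dien-1-yl]-2-methyloxiran-2-yl]methanol | OC[C@@]1(C)O[C@@H]1CC/C(C)=C/CC/C(C)=C/I | intermediate
9 | (2R,3S,6E,10E)-3-chloro-11-iodo-2,6,10-trimethylundeca-6,10-diene-1,2-diol | OC[C@@](C)(O)[C@@H](Cl)CC/C(C)=C/CC/C(C)=C/I | intermediate
10 | (3S,6E,10E)-3-chloro-11-iodo-6,10-dimethylundeca-6,10-dien-2-one | CC(=O)[C@@H](Cl)CC/C(C)=C/CC/C(C)=C/I | intermediate
11 | 4-(trimethylsilyl)but-3-yn-2-one | CC(=O)C#C[Si](C)(C)C | starting material
12 | lithium 4-(trimethylsilyl)but-1-en-3-yn-2-olate | [Li]OC(=C)C#C[Si](C)(C)C | intermediate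
13 | (5R,6S,9E,13E)-6-chloro-5-hydroxy-14-iodo-5,9,13-trimethyl-1-(trimethylsilyl)tetradeca-9,13-dien-1-yn-3-one | C[Si](C)(C)C#CC(=O)C[C@@](C)(O)[C@@H](Cl)CC/C(C)=C/CC/C(C)=C/I | intermediate
14 | (3S,5R,6S,9E,13E)-6-chloro-14-iodo-5,9,13-trimethyl-1-(trimethylsilyl)tetradeca-9,13-dien-1-yne-3,5-diol | C[Si](C)(C)C#C[C@@H](O)C[C@@](C)(O)[C@@H](Cl)CC/C(C)=C/CC/C(C)=C/I | intermediate
15 | (3S,5R,6S,9E,13E)-6-chloro-14-iodo-5,9,13-trimethyltetradeca-9,13-dien-1-yne-3,5-diol | C#C[C@@H](O)C[C@@](C)(O)[C@@H](Cl)CC/C(C)=C/CC/C(C)=C/I | intermediate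
16 | (3S,5R,6S,9E,13E)-6-chloro-14-iodo-5,9,13-trimethyltetradeca-1,9,13-triene-3,5-diol | C=C[C@@H](O)C[C@@](C)(O)[C@@H](Cl)CC/C(C)=C/CC/C(C)=C/I | intermediate
17 | (3S,5R,6S,9E,13E)-3-(2-bromo-1-ethoxyethoxy)-6-chloro-14-iodo-5,9,13-trimethyltetradeca-1,9,13-trien-5-ol (acetal epimers) | C=C[C@@H](OC(CBr)OCC)C[C@@](C)(O)[C@@H](Cl)CC/C(C)=C/CC/C(C)=C/I | intermediate
18 | (3aR,5E,9E,13S,14R,15aS)-13-chloro-2-ethoxy-6,10,14-trimethyl-2,3,3a,4,7,8,11,12,13,14,15,15a-dodecahydrocyclotetradeca[b]furan-14-ol (C2 epimers) | C1C(OCC)O[C@H]2C[C@@](C)(O)[C@@H](Cl)CC/C(C)=C/CC/C(C)=C/C[C@H]12 | intermediate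
19 | (3aR,5E,9E,13S,14R,15aS)-13-chloro-6,10,14-trimethyl-2,3,3a,4,7,8,11,12,13,14,15,15a-dodecahydrocyclotetradeca[b]furan-2,14-diol (lactol) | C1C(O)O[C@H]2C[C@@](C)(O)[C@@H](Cl)CC/C(C)=C/CC/C(C)=C/C[C@H]12 | intermediate
20 | (3aR,5E,9E,13S,14R,15aS)-13-chloro-14-hydroxy-6,10,14-trimethyl-3a,4,7,8,11,12,13,14,15,15a-decahydrocyclotetradeca[b]furan-2(3H)-one | C1C(=O)O[C@H]2C[C@@](C)(O)[C@@H](Cl)CC/C(C)=C/CC/C(C)=C/C[C@H]12 | intermediate
21 | (3aR,5E,9E,13S,14R,15aS)-13-chloro-6,10,14-trimethyl-14-[(trimethylsilyl)oxy]-3a,4,7,8,11,12,13,14,15,15a-decahydrocyclotetradeca[b]furan-2(3H)-one | C1C(=O)O[C@H]2C[C@@](C)(O[Si](C)(C)C)[C@@H](Cl)CC/C(C)=C/CC/C(C)=C/C[C@H]12 | intermediate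
22 | lithium enolate of 21 (2-lithiooxy-3a,15a-dihydrofuran form) | C1=C(O[Li])O[C@H]2C[C@@](C)(O[Si](C)(C)C)[C@@H](Cl)CC/C(C)=C/CC/C(C)=C/C[C@H]12 | intermediate
23 | 3-[(dimethylamino)methyl] derivative of 21 (C3 epimers) | CN(C)CC1C(=O)O[C@H]2C[C@@](C)(O[Si](C)(C)C)[C@@H](Cl)CC/C(C)=C/CC/C(C)=C/C[C@H]12 | intermediate
24 | trimethylammoniomethyl lactone iodide from 23 | C[N+](C)(C)CC1C(=O)O[C@H]2C[C@@](C)(O[Si](C)(C)C)[C@@H](Cl)CC/C(C)=C/CC/C(C)=C/C[C@H]12.[I-] | intermediate
25 | (3aR,5E,9E,13S,14R,15aS)-13-chloro-6,10,14-trimethyl-3-methylidene-14-[(trimethylsilyl)oxy]-3a,4,7,8,11,12,13,14,15,15a-decahydrocyclotetradeca[b]furan-2(3H)-one | C=C1C(=O)O[C@H]2C[C@@](C)(O[Si](C)(C)C)[C@@H](Cl)CC/C(C)=C/CC/C(C)=C/C[C@H]12 | intermediate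
26 | (3aR,5E,9E,13S,14R,15aS)-13-chloro-14-hydroxy-6,10,14-trimethyl-3-methylidene-3a,4,7,8,11,12,13,14,15,15a-decahydrocyclotetradeca[b]furan-2(3H)-one (CNP0247658.1) | C=C1C(=O)O[C@H]2C[C@@](C)(O)[C@@H](Cl)CC/C(C)=C/CC/C(C)=C/C[C@H]12 | target

**Step count**
Total: 17 steps. Longest linear sequence: 17 steps (1 to 26); 11 is used as purchased.

**Steps most likely to fail**

Step 12 (proposed new method). The cyclised C2 radical may be reduced or abstract hydrogen before it reaches the alkenylnickel centre of its own molecule, or alkenylnickel species may couple between molecules (oligomerisation). The fallback uses known chemistry only, sets out from 16 and comes back at 18; it separates radical cyclisation from ring closure. N-Iodosuccinimide and ethyl vinyl ether (CH2Cl2, −40 °C) convert 16 into the iodoacetal F1. BEt3/air (cat.) in benzene at rt then starts an iodine-atom-transfer Ueno–Stork cyclisation to the trans-4-(iodomethyl)oxolane F2, with the same C14 control of C1. Zinc dust/LiCl in THF–DMA at 30 °C inserts only into the primary alkyl C–I bond and gives the alkylzinc iodide F3 (not isolated). Slow addition of this solution to Pd2(dba)3/tri(2-furyl)phosphine at 50 °C closes the 14-membered ring by an intramolecular Negishi coupling and gives 18.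

Step 7. Proton transfer from the α-chloro ketone to the enolate may consume material and erode the chloride stereocenter, the hindered tertiary aldolate may revert (retro-aldol), or the Cornforth facial selectivity may be too low. The fallback sets out from 10 and comes back at 13; it builds the ynone in two acylation-type stages. The more nucleophilic lithium enolate of N-methoxy-N-methylacetamide (from the amide and LiN(iPr)2, THF, −78 °C) adds irreversibly to 10 and gives the β-hydroxy Weinreb amide F4, whose C3 epimers can be separated at this stage. Commercial lithium (trimethylsilyl)acetylide (2.5 equiv, THF, −78 → −20 °C, cold acidic quench) then converts F4 into 13.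

Step 10. Palladium may cleave the alkenyl C–I bond by hydrogenolysis, or the vinyl group may be over-reduced. The fallback sets out from 15 and comes back at 16; it uses neither hydrogen nor palladium. Cp2Zr(H)Cl (3.3 equiv, THF, rt) first turns both hydroxyls into zirconium alkoxides and then hydrozirconates the terminal alkyne only, giving the alkenylzirconocene F5 (not isolated); protonolysis with water gives 16.

**Further compounds**
F1 | step 12 | (3S,5R,6S,9E,13E)-6-chloro-3-(1-ethoxy-2-iodoethoxy)-14-iodo-5,9,13-trimethyltetradeca-1,9,13-trien-5-ol (iodoacetal) | C=C[C@@H](OC(CI)OCC)C[C@@](C)(O)[C@@H](Cl)CC/C(C)=C/CC/C(C)=C/I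
F2 | step 12 | (2R,3S,6E,10E)-3-chloro-1-[(2S,3R)-5-ethoxy-3-(iodomethyl)oxolan-2-yl]-11-iodo-2,6,10-trimethylundeca-6,10-dien-2-ol | C1C(OCC)O[C@@H](C[C@@](C)(O)[C@@H](Cl)CC/C(C)=C/CC/C(C)=C/I)[C@@H]1CI
F3 | step 12 | alkylzinc iodide from F2 (iodozinciomethyl in place of iodomethyl) | C1C(OCC)O[C@@H](C[C@@](C)(O)[C@@H](Cl)CC/C(C)=C/CC/C(C)=C/I)[C@@H]1C[Zn]I
F4 | step 7 | (3R,4S,7E,11E)-4-chloro-3-hydroxy-12-iodo-N-methoxy-N,3,7,11-tetramethyldodeca-7,11-dienamide | CON(C)C(=O)C[C@@](C)(O)[C@@H](Cl)CC/C(C)=C/CC/C(C)=C/I
F5 | step 10 | (E)-alkenylzirconocene chloride of 15 with both hydroxyls as chlorozirconocene alkoxides | Cl[Zr](C1C=CC=C1)(C1C=CC=C1)/C=C/[C@@H](O[Zr](Cl)(C1C=CC=C1)C1C=CC=C1)C[C@@](C)(O[Zr](Cl)(C1C=CC=C1)C1C=CC=C1)[C@@H](Cl)CC/C(C)=C/CC/C(C)=C/I
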